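**Plan**

1. The target is read as a dimer carrying a 4-hydroxybenzoate on the 3-OH of the lower (catechin) unit: upper unit 2R,3R,4R, lower unit 2R,3S.
2. Retrosynthesis: ten benzyl groups off; the interflavan C4–C8 bond is cut to an upper-unit 4-ol and the benzylated catechin ester; in the upper unit the O1–C8a and C4a–C4 bonds are then cut together to 3,5-bis(benzyloxy)benzyne and an acyclic β-hydroxy Weinreb amide, whose C2–C3 bond is cut by a glycolate aldol.
3. Enabling feature: in the upper unit, O1 and C4 of ring C sit on the neighbouring ring A carbons C8a and C4a, and only C4a has an oxygen-bearing neighbour (C5). A 3,5-dialkoxybenzyne takes an O-nucleophile at the carbon remote from its flanking alkoxy group and leaves the carbanion beside it, so one annulation with the chain O1–C2–C3–C4 (C4 as amide carbonyl, a helper oxidation level) closes ring C and fuses ring A with the 5,7-oxygen pattern in place.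
4. Forward: the aryne precursor (steps 1–3) and the aldol-derived amide (steps 4–6) are joined in the annulation; the C4 carbonyl is reduced to a 4-ol, which serves as leaving group for the Friedel–Crafts union with the catechin ester (steps 9–10); hydrogenolysis ends the route.
5. Stereochemistry: upper C2 and C3 come from an Evans syn glycolate aldol and pass unchanged through the annulation; upper C4 comes from stereoconvergent attack on the planar C4 cation anti to the C3 oxygen and the C2 aryl group; lower C2 and C3 come from (+)-catechin.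

Key step: step 7

Remark: the numbered starting materials (including 3,5-bis(benzyloxy)phenol) and 1-bromo-3,5-bis(benzyloxy)benzene are taken as purchasable, and the 4-ol 21 is used as its C4 epimer mixture because C4 is ionised in step 11.

**Route**

Step 1
Reactants: 1 3,5-bis(benzyloxy)phenol
Product: 2 3,5-bis(benzyloxy)phenyl N-(propan-2-yl)carbamate
Conditions: i-PrNCO, Et3N (cat.), CH2Cl2, rt
Reagents that add atoms: isopropyl isocyanate, CC(C)N=C=O
Why: Base-catalysed addition of the phenol to the isocyanate (carbamoylation) installs an ortho-directing group that can be removed later under mild conditions.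

Step 2
Reactants: 2 3,5-bis(benzyloxy)phenyl N-(propan-2-yl)carbamate
Product: 6 3,5-bis(benzyloxy)-2-(trimethylsilyl)phenyl N-(propan-2-yl)carbamate, via N-silyl carbamate 3 (not isolated), via ortho-lithiated carbamate 4 (not isolated), via bis-silyl carbamate 5 (not isolated)
Conditions: TBSOTf, TMEDA, Et2O, 0 °C to rt; n-BuLi, TMEDA, −78 °C; TMSCl, −78 °C to rt; aq NaHSO4
Reagents that add atoms: chlorotrimethylsilane, C[Si](C)(C)Cl
Why: Directed ortho-metalation: in-flask N-silylation masks the N–H, the carbamate and the neighbouring benzyloxy group together direct lithiation to C2, TMSCl traps the aryllithium, and the N-silyl group is hydrolysed on acidic work-up.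

Step 3
Reactants: 6 3,5-bis(benzyloxy)-2-(trimethylsilyl)phenyl N-(propan-2-yl)carbamate
Product: 8 3,5-bis(benzyloxy)-2-(trimethylsilyl)phenyl trifluoromethanesulfonate, via silylphenoxide 7 (not isolated)
Conditions: DBU, Et2NH, MeCN, 40 °C; then PhNTf2, rt
Reagents that add atoms: N-phenylbis(trifluoromethanesulfonimide), O=S(=O)(N(c1ccccc1)S(=O)(=O)C(F)(F)F)C(F)(F)F
Why: DBU induces E1cB loss of isopropyl isocyanate from the secondary carbamate (scavenged by Et2NH as a urea) and the phenoxide is O-triflated in the same flask, giving the ortho-silylaryl triflate aryne precursor.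

Step 4
Reactants: 9 (4S)-4-benzyl-1,3-oxazolidin-2-one; 10 2-(benzyloxy)acetyl chloride
Product: 12 (4S)-4-benzyl-3-[2-(benzyloxy)acetyl]-1,3-oxazolidin-2-one, via lithium oxazolidinide 11 (not isolated)
Conditions: n-BuLi, THF, −78 °C; then 10, −78 to 0 °C
Reagents that add atoms: none
Why: N-acylation of the lithiated oxazolidinone with an acid chloride is the standard entry to the imide needed for the Evans aldol.

Step 5
Reactants: 12 (4S)-4-benzyl-3-[2-(benzyloxy)acetyl]-1,3-oxazolidin-2-one; 13 3,4-bis(benzyloxy)benzaldehyde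
Product: 16 (4S)-4-benzyl-3-[(2S,3R)-2-(benzyloxy)-3-[3,4-bis(benzyloxy)phenyl]-3-hydroxypropanoyl]-1,3-oxazolidin-2-one, via boron Z-enolate 14 (not isolated), via boron aldolate 15 (not isolated)
Conditions: Bu2BOTf, Et3N, CH2Cl2, −78 to 0 °C; then pH 7 buffer, MeOH, H2O2, 0 °C
Reagents that add atoms: none
Why: Evans syn aldol: the Z-boron enolate reacts through a closed chair (Zimmerman–Traxler) transition state on the face away from the auxiliary benzyl group, so the auxiliary sets both the carbinol centre (3R, future C2) and the benzyloxy-bearing centre (2S, future C3) with the syn relation that becomes 2,3-cis in ring C, and the two oxygens arrive already differentiated.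

Step 6
Reactants: 16 (4S)-4-benzyl-3-[(2S,3R)-2-(benzyloxy)-3-[3,4-bis(benzyloxy)phenyl]-3-hydroxypropanoyl]-1,3-oxazolidin-2-one
Product: 17 (2S,3R)-2-(benzyloxy)-3-[3,4-bis(benzyloxy)phenyl]-3-hydroxy-N-methoxy-N-methylpropanamide
Conditions: AlMe3, MeNH(OMe)·HCl, CH2Cl2, −10 to 0 °C; aq potassium sodium tartrate
Reagents that add atoms: N,O-dimethylhydroxylamine hydrochloride, CNOC.Cl
Why: Aluminium amide transamidation of the imide, assisted by the free β-hydroxyl, removes the auxiliary without touching either stereocentre and gives the Weinreb amide.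

Step 7
Reactants: 17 (2S,3R)-2-(benzyloxy)-3-[3,4-bis(benzyloxy)phenyl]-3-hydroxy-N-methoxy-N-methylpropanamide; 8 3,5-bis(benzyloxy)-2-(trimethylsilyl)phenyl trifluoromethanesulfonate
Product: 20 (2R,3S)-3,5,7-tris(benzyloxy)-2-[3,4-bis(benzyloxy)phenyl]chroman-4-one, via 3,5-bis(benzyloxy)benzyne 18 (not isolated), via hemiaminal alkoxide 19 (not isolated)
Conditions: 8 (1.5 equiv), KF, 18-crown-6, THF, −20 °C to rt; pH 7 buffer
Reagents that add atoms: none
Why: Proposed new method: fluoride converts 8 into aryne 18, the fluoride-activated benzylic hydroxyl of 17 adds to the aryne carbon remote from the flanking benzyloxy group (future C8a, giving O1–C8a), and the carbanion left at C4a, beside the C5 benzyloxy group, adds to the Weinreb amide carbonyl (giving C4a–C4) and rests as hemiaminal alkoxide 19 until work-up releases ketone 20. The closest known reaction type is the aryne annulation of ortho-hydroxyaryl esters to xanthones (O-addition, then intramolecular acyl capture), combined with the known O–H insertion of arynes into aliphatic alcohols; new here are the sp3 three-atom tether and the amide acceptor. Ring C closes by 6-exo-trig attack of the C4a carbanion on the amide C=O, while ring A arrives intact from the aryne. No lasting stereocentre is created (the C4 hemiaminal carbon becomes C=O); C2 and C3 are carried over from 17 because the O1–C2 bond is never broken and the tetrahedral adduct masks the C4 carbonyl, so C3 should not enolise in the basic medium. The step needs regioselective aryne addition, secured by the inductive polarisation of the 3-alkoxyaryne by the C5 oxygen, and ring closure faster than protonation of the carbanion, favoured by the six-membered geometry and the aprotic medium in which the substrate hydroxyl is the only proton source.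

Step 8
Reactants: 20 (2R,3S)-3,5,7-tris(benzyloxy)-2-[3,4-bis(benzyloxy)phenyl]chroman-4-one
Product: 21 (2R,3R)-3,5,7-tris(benzyloxy)-2-[3,4-bis(benzyloxy)phenyl]chroman-4-ol (C4 epimer mixture)
Conditions: NaBH4, CeCl3·7H2O, MeOH/THF, −40 °C (crude 20 used at once)
Reagents that add atoms: none
Why: Luche reduction of the aryl ketone at low temperature should outrun base-mediated epimerisation at C3; the new C4 carbinol centre may form as either epimer (hydride expected mainly anti to the 3-benzyloxy group), which does not matter because C4 is ionised in step 11.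

Step 9
Reactants: 22 (+)-catechin
Product: 23 (2R,3S)-5,7-bis(benzyloxy)-2-[3,4-bis(benzyloxy)phenyl]chroman-3-ol
Conditions: BnBr, K2CO3, DMF, 0 °C to rt
Reagents that add atoms: benzyl bromide, BrCc1ccccc1
Why: Williamson etherification in which K2CO3 deprotonates only the four phenols, so the far less acidic aliphatic 3-OH stays free.

Step 10
Reactants: 23 (2R,3S)-5,7-bis(benzyloxy)-2-[3,4-bis(benzyloxy)phenyl]chroman-3-ol; 24 4-(benzyloxy)benzoic acid
Product: 25 (2R,3S)-5,7-bis(benzyloxy)-2-[3,4-bis(benzyloxy)phenyl]chroman-3-yl 4-(benzyloxy)benzoate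
Conditions: DCC, DMAP, CH2Cl2, rt
Reagents that add atoms: none
Why: Steglich esterification acylates the single free secondary hydroxyl with retention at C3, fixing the acylation site before the two flavan units are joined.

Step 11
Reactants: 21 (2R,3R)-3,5,7-tris(benzyloxy)-2-[3,4-bis(benzyloxy)phenyl]chroman-4-ol (C4 epimer mixture); 25 (2R,3S)-5,7-bis(benzyloxy)-2-[3,4-bis(benzyloxy)phenyl]chroman-3-yl 4-(benzyloxy)benzoate
Product: 27 (2R,3S)-5,7-bis(benzyloxy)-2-[3,4-bis(benzyloxy)phenyl]-8-[(2R,3R,4R)-3,5,7-tris(benzyloxy)-2-[3,4-bis(benzyloxy)phenyl]chroman-4-yl]chroman-3-yl 4-(benzyloxy)benzoate, via flavan-4-yl cation 26 (not isolated)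
Conditions: 25 (3 equiv), TMSOTf (0.2 equiv), CH2Cl2, −78 to −40 °C; Et3N quench
Reagents that add atoms: none
Why: Lewis-acid ionisation of either 4-ol epimer gives the same ring-A-stabilised cation 26 (stereoconvergent), and Friedel–Crafts attack by C8 of 25, the more accessible nucleophilic site of a benzylated catechin, occurs on the face opposite the 3-benzyloxy and 2-aryl groups to set C4 as R (3,4-trans), while the excess of 25 suppresses chain growth.

Step 12
Reactants: 27 (2R,3S)-5,7-bis(benzyloxy)-2-[3,4-bis(benzyloxy)phenyl]-8-[(2R,3R,4R)-3,5,7-tris(benzyloxy)-2-[3,4-bis(benzyloxy)phenyl]chroman-4-yl]chroman-3-yl 4-(benzyloxy)benzoate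
Product: 28 (2R,3S)-2-(3,4-dihydroxyphenyl)-8-[(2R,3R,4R)-2-(3,4-dihydroxyphenyl)-3,5,7-trihydroxychroman-4-yl]-5,7-dihydroxychroman-3-yl 4-hydroxybenzoate
Conditions: H2 (1 atm), Pd(OH)2 on carbon, THF/MeOH/H2O, rt
Reagents that add atoms: none
Why: Catalytic hydrogenolysis should remove all ten benzyl groups (nine aryl benzyl ethers and the 3-O-benzyl ether) while the benzoate ester, the ring C–O bonds and the interflavan bond are retained, as is usual for benzylated proanthocyanidin esters.

**Compound list**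

1 | 3,5-bis(benzyloxy)phenol | Oc1cc(OCc2ccccc2)cc(OCc2ccccc2)c1 | starting material
2 | 3,5-bis(benzyloxy)phenyl N-(propan-2-yl)carbamate | CC(C)NC(=O)Oc1cc(OCc2ccccc2)cc(OCc2ccccc2)c1 | intermediate
3 | 3,5-bis(benzyloxy)phenyl N-(tert-butyldimethylsilyl)-N-(propan-2-yl)carbamate (formed in the flask) | CC(C)N(C(=O)Oc1cc(OCc2ccccc2)cc(OCc2ccccc2)c1)[Si](C)(C)C(C)(C)C | intermediate
4 | 2-lithio derivative of 3, lithium between the carbamate oxygen and a benzyloxy group (formed in the flask) | CC(C)N(C(=O)Oc1cc(OCc2ccccc2)cc(OCc2ccccc2)c1[Li])[Si](C)(C)C(C)(C)C | intermediate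
5 | 3,5-bis(benzyloxy)-2-(trimethylsilyl)phenyl N-(tert-butyldimethylsilyl)-N-(propan-2-yl)carbamate (formed in the flask) | CC(C)N(C(=O)Oc1cc(OCc2ccccc2)cc(OCc2ccccc2)c1[Si](C)(C)C)[Si](C)(C)C(C)(C)C | intermediate
6 | 3,5-bis(benzyloxy)-2-(trimethylsilyl)phenyl N-(propan-2-yl)carbamate | CC(C)NC(=O)Oc1cc(OCc2ccccc2)cc(OCc2ccccc2)c1[Si](C)(C)C | intermediate
7 | 3,5-bis(benzyloxy)-2-(trimethylsilyl)phenol, present as its amidinium phenoxide (formed in the flask) | Oc1cc(OCc2ccccc2)cc(OCc2ccccc2)c1[Si](C)(C)C | intermediate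
8 | 3,5-bis(benzyloxy)-2-(trimethylsilyl)phenyl trifluoromethanesulfonate | C[Si](C)(C)c1c(OS(=O)(=O)C(F)(F)F)cc(OCc2ccccc2)cc1OCc1ccccc1 | intermediate
9 | (4S)-4-benzyl-1,3-oxazolidin-2-one | O=C1N[C@@H](Cc2ccccc2)CO1 | starting material
10 | 2-(benzyloxy)acetyl chloride | O=C(Cl)COCc1ccccc1 | starting material
11 | N-lithio-(4S)-4-benzyl-1,3-oxazolidin-2-one (formed in the flask) | O=C1N([Li])[C@@H](Cc2ccccc2)CO1 | intermediate
12 | (4S)-4-benzyl-3-[2-(benzyloxy)acetyl]-1,3-oxazolidin-2-one | O=C(COCc1ccccc1)N1[C@@H](Cc2ccccc2)COC1=O | intermediate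
13 | 3,4-bis(benzyloxy)benzaldehyde | O=Cc1ccc(OCc2ccccc2)c(OCc2ccccc2)c1 | starting material
14 | (Z)-dibutylboron enolate of 12 (formed in the flask) | CCCCB(CCCC)O/C(=C\OCc1ccccc1)N1[C@@H](Cc2ccccc2)COC1=O | intermediate
15 | O-dibutylboryl aldolate of 16 (formed in the flask) | O=C([C@@H](OCc1ccccc1)[C@H](OB(CCCC)CCCC)c1ccc(OCc2ccccc2)c(OCc2ccccc2)c1)N1[C@@H](Cc2ccccc2)COC1=O | intermediate
16 | (4S)-4-benzyl-3-[(2S,3R)-2-(benzyloxy)-3-[3,4-bis(benzyloxy)phenyl]-3-hydroxypropanoyl]-1,3-oxazolidin-2-one | O=C([C@@H](OCc1ccccc1)[C@H](O)c1ccc(OCc2ccccc2)c(OCc2ccccc2)c1)N1[C@@H](Cc2ccccc2)COC1=O | intermediate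
17 | (2S,3R)-2-(benzyloxy)-3-[3,4-bis(benzyloxy)phenyl]-3-hydroxy-N-methoxy-N-methylpropanamide | CON(C)C(=O)[C@@H](OCc1ccccc1)[C@H](O)c1ccc(OCc2ccccc2)c(OCc2ccccc2)c1 | intermediate
18 | 3,5-bis(benzyloxy)benzyne (1,2-didehydro-3,5-bis(benzyloxy)benzene; formed in the flask) | C1(OCc2ccccc2)=CC(OCc2ccccc2)=CC#C1 | intermediate
19 | (2R,3S)-3,5,7-tris(benzyloxy)-2-[3,4-bis(benzyloxy)phenyl]-4-[methoxy(methyl)amino]chroman-4-ol, present as its potassium alkoxide, C4 undefined (formed in the flask) | CON(C)C1(O)c2c(OCc3ccccc3)cc(OCc3ccccc3)cc2O[C@H](c2ccc(OCc3ccccc3)c(OCc3ccccc3)c2)[C@@H]1OCc1ccccc1 | intermediate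
20 | (2R,3S)-3,5,7-tris(benzyloxy)-2-[3,4-bis(benzyloxy)phenyl]chroman-4-one (2,3-cis) | O=C1c2c(OCc3ccccc3)cc(OCc3ccccc3)cc2O[C@H](c2ccc(OCc3ccccc3)c(OCc3ccccc3)c2)[C@@H]1OCc1ccccc1 | intermediate
21 | (2R,3R)-3,5,7-tris(benzyloxy)-2-[3,4-bis(benzyloxy)phenyl]chroman-4-ol (2,3-cis; C4 epimer mixture) | OC1c2c(OCc3ccccc3)cc(OCc3ccccc3)cc2O[C@H](c2ccc(OCc3ccccc3)c(OCc3ccccc3)c2)[C@@H]1OCc1ccccc1 | intermediate
22 | (+)-catechin, (2R,3S)-2-(3,4-dihydroxyphenyl)chroman-3,5,7-triol | O[C@H]1Cc2c(O)cc(O)cc2O[C@@H]1c1ccc(O)c(O)c1 | starting material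
23 | (2R,3S)-5,7-bis(benzyloxy)-2-[3,4-bis(benzyloxy)phenyl]chroman-3-ol | O[C@H]1Cc2c(OCc3ccccc3)cc(OCc3ccccc3)cc2O[C@@H]1c1ccc(OCc2ccccc2)c(OCc2ccccc2)c1 | intermediate
24 | 4-(benzyloxy)benzoic acid | OC(=O)c1ccc(OCc2ccccc2)cc1 | starting material
25 | (2R,3S)-5,7-bis(benzyloxy)-2-[3,4-bis(benzyloxy)phenyl]chroman-3-yl 4-(benzyloxy)benzoate | O=C(O[C@H]1Cc2c(OCc3ccccc3)cc(OCc3ccccc3)cc2O[C@@H]1c1ccc(OCc2ccccc2)c(OCc2ccccc2)c1)c1ccc(OCc2ccccc2)cc1 | intermediate
26 | C4 cation of 21, (2R)-3,5,7-tris(benzyloxy)-2-[3,4-bis(benzyloxy)phenyl]chroman-4-ylium, 2,3-cis (formed in the flask) | [CH+]1c2c(OCc3ccccc3)cc(OCc3ccccc3)cc2O[C@H](c2ccc(OCc3ccccc3)c(OCc3ccccc3)c2)[C@@H]1OCc1ccccc1 | intermediate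
27 | (2R,3S)-5,7-bis(benzyloxy)-2-[3,4-bis(benzyloxy)phenyl]-8-[(2R,3R,4R)-3,5,7-tris(benzyloxy)-2-[3,4-bis(benzyloxy)phenyl]chroman-4-yl]chroman-3-yl 4-(benzyloxy)benzoate | O=C(O[C@H]1Cc2c(OCc3ccccc3)cc(OCc3ccccc3)c([C@H]3c4c(OCc5ccccc5)cc(OCc5ccccc5)cc4O[C@H](c4ccc(OCc5ccccc5)c(OCc5ccccc5)c4)[C@@H]3OCc3ccccc3)c2O[C@@H]1c1ccc(OCc2ccccc2)c(OCc2ccccc2)c1)c1ccc(OCc2ccccc2)cc1 | intermediate
28 | (2R,3S)-2-(3,4-dihydroxyphenyl)-8-[(2R,3R,4R)-2-(3,4-dihydroxyphenyl)-3,5,7-trihydroxychroman-4-yl]-5,7-dihydroxychroman-3-yl 4-hydroxybenzoate | O=C(O[C@H]1Cc2c(O)cc(O)c([C@H]3c4c(O)cc(O)cc4O[C@H](c4ccc(O)c(O)c4)[C@@H]3O)c2O[C@@H]1c1ccc(O)c(O)c1)c1ccc(O)cc1 | target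

**Step count and risks**

Total step count: 12. Longest linear sequence: 7 steps (steps 4, 5, 6, 7, 8, 11, 12; the aryne branch, steps 1, 2, 3, 7, 8, 11, 12, is equally long).

Steps most likely to fail:

Step 7. The C4a carbanion may be protonated before it reaches the amide, so that only O-arylation occurs. Alternatively, the hemiaminal may collapse early and the free ketone may then epimerise at C3 or open by β-elimination of the ring oxygen in the basic medium. The fallback separates the two bond formations and uses known chemistry. It sets out from 17: a palladium-catalysed C–O cross-coupling with 1-bromo-3,5-bis(benzyloxy)benzene ([(allyl)PdCl]2, RockPhos, Cs2CO3, toluene, 90 °C) should give the aryl ether (2S,3R)-2-(benzyloxy)-3-[3,4-bis(benzyloxy)phenyl]-3-[3,5-bis(benzyloxy)phenoxy]-N-methoxy-N-methylpropanamide F1. Reduction with i-Bu2AlH (THF, −78 °C) should give the aldehyde (2S,3R)-2-(benzyloxy)-3-[3,4-bis(benzyloxy)phenyl]-3-[3,5-bis(benzyloxy)phenoxy]propanal F2. A mild Lewis acid (Sc(OTf)3, CH2Cl2, −40 °C) should then close ring C by intramolecular Friedel–Crafts hydroxyalkylation at either of the two equivalent positions ortho to the ether oxygen. The fallback comes back to the route at 21, bypassing 20.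

Step 11. The acylated nucleophile 25 may react too slowly, so that self-condensation of the cation through the nucleophilic ring A of the upper unit (oligomerisation) or attack through C6 of the lower unit takes over. The fallback changes the order of union and acylation. It sets out from 21 and 23: the same ionisation (TMSOTf, CH2Cl2, −78 °C) with the more nucleophilic free alcohol 23 in excess should give the dimer (2R,3S)-5,7-bis(benzyloxy)-2-[3,4-bis(benzyloxy)phenyl]-8-[(2R,3R,4R)-3,5,7-tris(benzyloxy)-2-[3,4-bis(benzyloxy)phenyl]chroman-4-yl]chroman-3-ol F3. Its only free hydroxyl, at C3 of the lower unit, is then esterified with 24 (DCC, DMAP, CH2Cl2), and the fallback comes back to the route at 27.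

Step 2. Lithiation may compete at a benzylic CH2 of the benzyl ethers (followed by Wittig rearrangement) or at C4 between the two benzyloxy groups, instead of ortho to the carbamate. The fallback replaces deprotonation by halogen–metal exchange. It sets out from 1: ortho-selective bromination (NBS, i-Pr2NH cat., CH2Cl2, 0 °C) should give 2-bromo-3,5-bis(benzyloxy)phenol F4, and O-silylation with hexamethyldisilazane (THF, reflux) should give [2-bromo-3,5-bis(benzyloxy)phenoxy]trimethylsilane F5. Treatment with n-BuLi (THF, −100 °C) should trigger bromine–lithium exchange, faster than any deprotonation, and 1,3 O-to-C silyl migration (retro-Brook rearrangement). The fallback comes back to the route at 7, formed as its lithium phenoxide and triflated in the same flask with Tf2O to give 8, bypassing 2 and 6.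

**Further compounds**

F1 | step 7 | (2S,3R)-2-(benzyloxy)-3-[3,4-bis(benzyloxy)phenyl]-3-[3,5-bis(benzyloxy)phenoxy]-N-methoxy-N-methylpropanamide | CON(C)C(=O)[C@@H](OCc1ccccc1)[C@H](Oc1cc(OCc2ccccc2)cc(OCc2ccccc2)c1)c1ccc(OCc2ccccc2)c(OCc2ccccc2)c1
F2 | step 7 | (2S,3R)-2-(benzyloxy)-3-[3,4-bis(benzyloxy)phenyl]-3-[3,5-bis(benzyloxy)phenoxy]propanal | O=C[C@@H](OCc1ccccc1)[C@H](Oc1cc(OCc2ccccc2)cc(OCc2ccccc2)c1)c1ccc(OCc2ccccc2)c(OCc2ccccc2)c1
F3 | step 11 | (2R,3S)-5,7-bis(benzyloxy)-2-[3,4-bis(benzyloxy)phenyl]-8-[(2R,3R,4R)-3,5,7-tris(benzyloxy)-2-[3,4-bis(benzyloxy)phenyl]chroman-4-yl]chroman-3-ol | O[C@H]1Cc2c(OCc3ccccc3)cc(OCc3ccccc3)c([C@H]3c4c(OCc5ccccc5)cc(OCc5ccccc5)cc4O[C@H](c4ccc(OCc5ccccc5)c(OCc5ccccc5)c4)[C@@H]3OCc3ccccc3)c2O[C@@H]1c1ccc(OCc2ccccc2)c(OCc2ccccc2)c1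
F4 | step 2 | 2-bromo-3,5-bis(benzyloxy)phenol | Oc1cc(OCc2ccccc2)cc(OCc2ccccc2)c1Br
F5 | step 2 | [2-bromo-3,5-bis(benzyloxy)phenoxy]trimethylsilane | C[Si](C)(C)Oc1cc(OCc2ccccc2)cc(OCc2ccccc2)c1Br
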